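## Retrosynthetic overview

- Last operation: fluoride removal of two silyl groups from the bis-silyl (3R)-isoflavan.
- Key disconnection: ring C (C4–C4a) and the C3–aryl bond are made together by ionising an (R)-1-aryloxy-3-arylpropan-2-yl triflate; ring B shifts 1,2 through a phenonium ion and ring A closes onto the vacated CH2.
- The carbinol comes from a ring B aryllithium and an (R)-aryl glycidyl ether; C2–C3–C4 and the stereocentre come from (S)-glycidol, ring A from resorcinol.
- Ring B bromide: resorcinol → 4-bromoresorcinol → dimethylpyran annulation with 3-methylbut-2-enal → C-prenylation at the one free ortho carbon → silyl ether.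
- Ring order: the dimethylpyran on ring B first, ring C last; rings A and B are both bought as resorcinol.

Assumption: the target is the (3R)-isoflavan encoded by the given SMILES, and (S)-glycidol is bought in ≥98% ee.

## Route

Step 1
Reactants: 1 resorcinol (benzene-1,3-diol)
Product: 2 4-bromobenzene-1,3-diol
Conditions: NBS (1.0 equiv), MeCN, −20 °C → rt
Reagents that add atoms: N-bromosuccinimide, O=C1CCC(=O)N1Br
Why: electrophilic aromatic bromination goes to C4 (ortho to one OH, para to the other), the most activated unhindered site, and one equivalent at low temperature limits dibromination.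

Step 2
Reactants: 2 4-bromobenzene-1,3-diol; 3 3-methylbut-2-enal
Product: 4 6-bromo-2,2-dimethyl-2H-chromen-7-ol
Conditions: ethylenediammonium diacetate (10 mol %), toluene, 110 °C, Dean–Stark
Reagents that add atoms: none
Why: formal [3+3] chromene annulation (amine-catalysed Knoevenagel-type C-alkylation at C6 of 2, which is para to one OH and ortho to the other, then dehydration and oxa-6π ring closure onto the adjacent oxygen); no stereocentre is formed.

Step 3
Reactants: 4 6-bromo-2,2-dimethyl-2H-chromen-7-ol; 5 1-bromo-3-methylbut-2-ene (prenyl bromide)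
Product: 7 6-bromo-2,2-dimethyl-8-(3-methylbut-2-en-1-yl)-2H-chromen-7-ol, via sodium phenoxide 6 (not isolated)
Conditions: NaH (1.05 equiv), toluene, 0 °C; then 5 (1.1 equiv), rt
Reagents that add atoms: none
Why: ortho-C-alkylation of a contact-ion-pair sodium phenoxide in a non-polar solvent; C8 is the only free ortho carbon (C6 carries Br, the para carbon is ring-fused), so C-attack can give only one regioisomer.

Step 4
Reactants: 7 6-bromo-2,2-dimethyl-8-(3-methylbut-2-en-1-yl)-2H-chromen-7-ol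
Product: 8 {[6-bromo-2,2-dimethyl-8-(3-methylbut-2-en-1-yl)-2H-chromen-7-yl]oxy}triisopropylsilane
Conditions: TIPSOTf (1.2 equiv), 2,6-lutidine (1.5 equiv), CH2Cl2, 0 °C
Reagents that add atoms: triisopropylsilyl triflate, CC(C)[Si](OS(=O)(=O)C(F)(F)F)(C(C)C)C(C)C
Why: O-silylation of a hindered phenol with a silyl triflate; the bulky, weakly nucleophilic silyl ether survives aryllithium formation and cannot act as an oxygen neighbouring group in step 8.

Step 5
Reactants: 1 resorcinol (2.0 equiv)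
Product: 9 3-(triisopropylsilyloxy)phenol
Conditions: TIPSCl (1.0 equiv), imidazole (1.2 equiv), DMF, 0 °C → rt
Reagents that add atoms: chlorotriisopropylsilane, CC(C)[Si](Cl)(C(C)C)C(C)C
Why: statistical mono-silylation of a symmetrical diol with the diol in excess; unreacted resorcinol is washed out with water.

Step 6
Reactants: 9 3-(triisopropylsilyloxy)phenol; 10 (S)-glycidol, [(2S)-oxiran-2-yl]methanol
Product: 11 triisopropyl{3-[(2R)-oxiran-2-ylmethoxy]phenoxy}silane
Conditions: PPh3, DIAD, THF, 0 °C → rt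
Reagents that add atoms: none
Why: Mitsunobu etherification at the primary carbon leaves the stereocentre untouched; the descriptor changes from S to R only because CH2OAr outranks the ring CH2 whereas CH2OH does not.

Step 7
Reactants: 8 {[6-bromo-2,2-dimethyl-8-(3-methylbut-2-en-1-yl)-2H-chromen-7-yl]oxy}triisopropylsilane; 11 triisopropyl{3-[(2R)-oxiran-2-ylmethoxy]phenoxy}silane
Product: 13 (2R)-1-[2,2-dimethyl-8-(3-methylbut-2-en-1-yl)-7-(triisopropylsilyloxy)-2H-chromen-6-yl]-3-[3-(triisopropylsilyloxy)phenoxy]propan-2-ol, via aryllithium 12 (not isolated)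
Conditions: 8 (1.3 equiv), n-BuLi (1.3 equiv), THF, −78 °C; then 11 (1.0 equiv), BF3·OEt2 (1.3 equiv), −78 °C
Reagents that add atoms: none
Why: bromine–lithium exchange followed by BF3-assisted SN2 opening of the epoxide at its terminal CH2; the stereocentre is not involved and stays R, and −78 °C prevents silyl migration to the lithiated carbon.

Step 8
Reactants: 13 (2R)-1-[2,2-dimethyl-8-(3-methylbut-2-en-1-yl)-7-(triisopropylsilyloxy)-2H-chromen-6-yl]-3-[3-(triisopropylsilyloxy)phenoxy]propan-2-ol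
Product: 16 (3R)-3-[2,2-dimethyl-8-(3-methylbut-2-en-1-yl)-7-(triisopropylsilyloxy)-2H-chromen-6-yl]-7-(triisopropylsilyloxy)-3,4-dihydro-2H-chromene, via secondary triflate 14 (not isolated), via phenonium triflate 15 (not isolated)
Conditions: Tf2O (1.15 equiv), 2,6-di-tert-butyl-4-methylpyridine (2.5 equiv), CH2Cl2 (0.02 M), −78 → −20 °C
Reagents that add atoms: none
Why: Proposed new method: a migratory Friedel–Crafts cycloalkylation in which O-triflation gives 14, ring B (activated by its para ring oxygen) displaces triflate from the back with inversion to form the spiro-cyclopropyl phenonium ion 15, and ring A (at its carbon para to the silyloxy group and ortho to the ether oxygen) opens 15 at the unsubstituted CH2 in a six-membered closure, so ring B ends on the former carbinol carbon (net 1,2-aryl shift) and the (R)-carbinol is converted stereospecifically into the (3R)-isoflavan; the closest known reaction types are phenonium-ion solvolyses of β-arylalkyl sulfonates and the acid-promoted 6-endo cyclisation of aryl glycidyl ethers to chroman-3-ols.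

Step 9
Reactants: 16 (3R)-3-[2,2-dimethyl-8-(3-methylbut-2-en-1-yl)-7-(triisopropylsilyloxy)-2H-chromen-6-yl]-7-(triisopropylsilyloxy)-3,4-dihydro-2H-chromene
Product: 17 (3R)-3-[7-hydroxy-2,2-dimethyl-8-(3-methylbut-2-en-1-yl)-2H-chromen-6-yl]-3,4-dihydro-2H-chromen-7-ol
Conditions: Bu4NF (2.4 equiv), AcOH (2.4 equiv), THF, 0 °C
Reagents that add atoms: none
Why: fluoride cleavage of both aryl silyl ethers under buffered conditions leaves the prenyl group, the chromene alkene and the non-acidic C3 stereocentre untouched.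

## Compound list

1 | resorcinol (benzene-1,3-diol) | Oc1cccc(O)c1 | starting material
2 | 4-bromobenzene-1,3-diol | Oc1ccc(Br)c(O)c1 | intermediate
3 | 3-methylbut-2-enal | CC(C)=CC=O | starting material
4 | 6-bromo-2,2-dimethyl-2H-chromen-7-ol | CC1(C)C=Cc2cc(Br)c(O)cc2O1 | intermediate
5 | 1-bromo-3-methylbut-2-ene (prenyl bromide) | CC(C)=CCBr | starting material
6 | sodium 6-bromo-2,2-dimethyl-2H-chromen-7-olate | [Na+].[O-]c1cc2OC(C)(C)C=Cc2cc1Br | intermediate (not isolated)
7 | 6-bromo-2,2-dimethyl-8-(3-methylbut-2-en-1-yl)-2H-chromen-7-ol | CC(C)=CCc1c(O)c(Br)cc2c1OC(C)(C)C=C2 | intermediate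
8 | {[6-bromo-2,2-dimethyl-8-(3-methylbut-2-en-1-yl)-2H-chromen-7-yl]oxy}triisopropylsilane | CC(C)=CCc1c(O[Si](C(C)C)(C(C)C)C(C)C)c(Br)cc2c1OC(C)(C)C=C2 | intermediate
9 | 3-(triisopropylsilyloxy)phenol | CC(C)[Si](Oc1cccc(O)c1)(C(C)C)C(C)C | intermediate
10 | (S)-glycidol, [(2S)-oxiran-2-yl]methanol | OC[C@H]1CO1 | starting material
11 | triisopropyl{3-[(2R)-oxiran-2-ylmethoxy]phenoxy}silane | CC(C)[Si](Oc1cccc(OC[C@H]2CO2)c1)(C(C)C)C(C)C | intermediate
12 | [2,2-dimethyl-8-(3-methylbut-2-en-1-yl)-7-(triisopropylsilyloxy)-2H-chromen-6-yl]lithium | CC(C)=CCc1c(O[Si](C(C)C)(C(C)C)C(C)C)c([Li])cc2c1OC(C)(C)C=C2 | intermediate (not isolated)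
13 | (2R)-1-[2,2-dimethyl-8-(3-methylbut-2-en-1-yl)-7-(triisopropylsilyloxy)-2H-chromen-6-yl]-3-[3-(triisopropylsilyloxy)phenoxy]propan-2-ol | CC(C)=CCc1c(O[Si](C(C)C)(C(C)C)C(C)C)c(C[C@@H](O)COc3cccc(O[Si](C(C)C)(C(C)C)C(C)C)c3)cc2c1OC(C)(C)C=C2 | intermediate
14 | (2R)-1-[2,2-dimethyl-8-(3-methylbut-2-en-1-yl)-7-(triisopropylsilyloxy)-2H-chromen-6-yl]-3-[3-(triisopropylsilyloxy)phenoxy]propan-2-yl trifluoromethanesulfonate | CC(C)=CCc1c(O[Si](C(C)C)(C(C)C)C(C)C)c(C[C@@H](OS(=O)(=O)C(F)(F)F)COc3cccc(O[Si](C(C)C)(C(C)C)C(C)C)c3)cc2c1OC(C)(C)C=C2 | intermediate (not isolated)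
15 | phenonium triflate: ring B spiro-fused through its former attachment carbon to a cyclopropane made of C1 and C2 of the propane chain, drawn as the pyran oxocarbenium form; C2 is R, the spiro carbon is undefined (both forms give the same product) | CC(C)=CCC1=C(O[Si](C(C)C)(C(C)C)C(C)C)C2(C[C@H]2COc3cccc(O[Si](C(C)C)(C(C)C)C(C)C)c3)C=C4C=CC(C)(C)[O+]=C14.[O-]S(=O)(=O)C(F)(F)F | intermediate (not isolated)
16 | (3R)-3-[2,2-dimethyl-8-(3-methylbut-2-en-1-yl)-7-(triisopropylsilyloxy)-2H-chromen-6-yl]-7-(triisopropylsilyloxy)-3,4-dihydro-2H-chromene | CC(C)=CCc1c(O[Si](C(C)C)(C(C)C)C(C)C)c([C@@H]3COc4cc(O[Si](C(C)C)(C(C)C)C(C)C)ccc4C3)cc2c1OC(C)(C)C=C2 | intermediate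
17 | (3R)-3-[7-hydroxy-2,2-dimethyl-8-(3-methylbut-2-en-1-yl)-2H-chromen-6-yl]-3,4-dihydro-2H-chromen-7-ol | CC(C)=CCc1c(O)c([C@@H]2COc3cc(O)ccc3C2)cc2c1OC(C)(C)C=C2 | target

## Step count and risks

Total step count: 9. Longest linear sequence: 7 (steps 1, 2, 3, 4, 7, 8, 9).

**Step 8 (the new reaction).** It can fail in four ways:
- ring A closes at the substituted phenonium carbon, or without aryl participation, giving a 3-benzyl-2,3-dihydrobenzofuran with no shift;
- a hydride shift gives the 4-aryl isomer;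
- the triflate eliminates;
- ring A attacks at its carbon between the two oxygens.

The fallback uses known chemistry only (auxiliary-controlled enolate alkylation, then Pd-catalysed C–O ring closure). It sets out from bromide 8 and comes back at 16. Aryllithium 12, made from 8 as in step 7, opens oxirane (BF3·OEt2, THF, −78 °C) to give 2-[2,2-dimethyl-8-(3-methylbut-2-en-1-yl)-7-(triisopropylsilyloxy)-2H-chromen-6-yl]ethan-1-ol F1. Oxidation (TEMPO cat., PhI(OAc)2, MeCN–H2O) gives the corresponding arylacetic acid F2. N-Acylation of (R)-4-benzyloxazolidin-2-one (t-BuCOCl, Et3N, LiCl, THF) gives the acyl oxazolidinone F3. Separately, 3-bromo-4-methylphenol is silylated (TIPSCl, imidazole, DMF) to (3-bromo-4-methylphenoxy)triisopropylsilane F4 and brominated at the methyl group (NBS, AIBN, PhCF3, 80 °C) to [3-bromo-4-(bromomethyl)phenoxy]triisopropylsilane F5. Alkylation of F3 with F5 (NaN(SiMe3)2, THF, −78 °C) gives the (2R)-alkylated imide F6; the auxiliary benzyl group shields one enolate face. Reduction with LiBH4 (Et2O, 1 equiv MeOH, 0 °C) gives the (2R)-2-aryl-3-(2-bromoaryl)propan-1-ol F7. Intramolecular C–O coupling (Pd(OAc)2, 2-(di-tert-butylphosphino)-1,1'-binaphthyl, Cs2CO3, toluene, 70 °C) closes ring C to 16.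

**Step 3.** O-prenylation and double alkylation compete with ortho-C-prenylation. The fallback sets out from 4 and comes back at 7. O-Alkylation of 4 with 3-chloro-3-methylbut-1-yne (CuCl2·2H2O 1 mol %, DBU, MeCN, 0 °C) gives 6-bromo-2,2-dimethyl-7-[(2-methylbut-3-yn-2-yl)oxy]-2H-chromene F8. Semi-hydrogenation (H2 1 atm, Pd/CaCO3 poisoned with Pb(OAc)2, quinoline, EtOAc) gives 6-bromo-2,2-dimethyl-7-[(2-methylbut-3-en-2-yl)oxy]-2H-chromene F9. Heating (N,N-diethylaniline, 120 °C) effects an aromatic Claisen rearrangement that delivers the allyl terminus to C8, the only free ortho carbon, giving 7.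

**Step 2.** Attack at the carbon between the two hydroxyls of 2 (angular 5-hydroxychromenes) and a second annulation on the product are possible. The fallback reverses the order of ring formation and halogenation; it sets out from 1 and comes back at 4, so step 1 is not needed. Resorcinol 1 is condensed with 3 (pyridine, 140 °C, sealed tube) to 2,2-dimethyl-2H-chromen-7-ol F10. This is then brominated at C6, ortho to the hydroxyl and para to the ring oxygen (NBS 1.0 equiv, CH2Cl2, −78 °C), to give 4.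

## Further compounds

F1 | step 8 | 2-[2,2-dimethyl-8-(3-methylbut-2-en-1-yl)-7-(triisopropylsilyloxy)-2H-chromen-6-yl]ethan-1-ol | CC(C)=CCc1c(O[Si](C(C)C)(C(C)C)C(C)C)c(CCO)cc2c1OC(C)(C)C=C2
F2 | step 8 | 2-[2,2-dimethyl-8-(3-methylbut-2-en-1-yl)-7-(triisopropylsilyloxy)-2H-chromen-6-yl]acetic acid | CC(C)=CCc1c(O[Si](C(C)C)(C(C)C)C(C)C)c(CC(=O)O)cc2c1OC(C)(C)C=C2
F3 | step 8 | (4R)-4-benzyl-3-{2-[2,2-dimethyl-8-(3-methylbut-2-en-1-yl)-7-(triisopropylsilyloxy)-2H-chromen-6-yl]acetyl}oxazolidin-2-one | CC(C)=CCc1c(O[Si](C(C)C)(C(C)C)C(C)C)c(CC(=O)N3[C@H](Cc4ccccc4)COC3=O)cc2c1OC(C)(C)C=C2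
F4 | step 8 | (3-bromo-4-methylphenoxy)triisopropylsilane | Cc1ccc(O[Si](C(C)C)(C(C)C)C(C)C)cc1Br
F5 | step 8 | [3-bromo-4-(bromomethyl)phenoxy]triisopropylsilane | BrCc1ccc(O[Si](C(C)C)(C(C)C)C(C)C)cc1Br
F6 | step 8 | (4R)-4-benzyl-3-{(2R)-3-[2-bromo-4-(triisopropylsilyloxy)phenyl]-2-[2,2-dimethyl-8-(3-methylbut-2-en-1-yl)-7-(triisopropylsilyloxy)-2H-chromen-6-yl]propanoyl}oxazolidin-2-one | CC(C)=CCc1c(O[Si](C(C)C)(C(C)C)C(C)C)c([C@@H](Cc5ccc(O[Si](C(C)C)(C(C)C)C(C)C)cc5Br)C(=O)N3[C@H](Cc4ccccc4)COC3=O)cc2c1OC(C)(C)C=C2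
F7 | step 8 | (2R)-3-[2-bromo-4-(triisopropylsilyloxy)phenyl]-2-[2,2-dimethyl-8-(3-methylbut-2-en-1-yl)-7-(triisopropylsilyloxy)-2H-chromen-6-yl]propan-1-ol | CC(C)=CCc1c(O[Si](C(C)C)(C(C)C)C(C)C)c([C@@H](Cc3ccc(O[Si](C(C)C)(C(C)C)C(C)C)cc3Br)CO)cc2c1OC(C)(C)C=C2
F8 | step 3 | 6-bromo-2,2-dimethyl-7-[(2-methylbut-3-yn-2-yl)oxy]-2H-chromene | C#CC(C)(C)Oc1cc2OC(C)(C)C=Cc2cc1Br
F9 | step 3 | 6-bromo-2,2-dimethyl-7-[(2-methylbut-3-en-2-yl)oxy]-2H-chromene | C=CC(C)(C)Oc1cc2OC(C)(C)C=Cc2cc1Br
F10 | step 2 | 2,2-dimethyl-2H-chromen-7-ol | CC1(C)C=Cc2ccc(O)cc2O1
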